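## Retrosynthetic overview

1. Daphnodorin C ⇐ neutral hydrogenolysis of four aryl benzyl ethers on the intact spiro skeleton.
2. Spiro-dihydrofuran ring (spiro C–CH(Ar) bond, CH(Ar)–O bond, both new stereocentres) ⇐ a new chiral-phosphoric-acid-catalysed (4+1) annulation of a 2-(7-hydroxyflavan-8-yl)benzofuran-3(2H)-one with 4-hydroxybenzaldehyde.
3. Flavan C8–benzofuranone C2 bond ⇐ Friedel–Crafts reaction of a (2S)-flavan-7-ol with the cyclic hemiacetal of a phloroglucinyl glyoxal (benzofuranone ring made by Riley oxidation).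
4. (2S)-Flavan ⇐ Mitsunobu ring closure (inversion) of an (R)-carbinol from asymmetric transfer hydrogenation of a dihydrochalcone, itself from a Claisen–Schmidt condensation.
5. Ring order: chroman (flavan) first, benzofuranone second, spiro-dihydrofuran last.

Assumption: the enantiomer of TRIP that leads to 18 is used in step 11; the Ir ligand antipode in the step 7 fallback is taken to give the drawn configuration, and the mirror-image catalyst is used if the sense proves opposite; reagents are not numbered, only starting materials, intermediates and products are.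

## Route

Step 1
Reactants: 1 2,4,6-trihydroxybenzaldehyde
Product: 2 2-hydroxy-4,6-bis(methoxymethoxy)benzaldehyde
Conditions: MOMCl (2.2 equiv), K2CO3, acetone, 0 °C → rt
Reagents that add atoms: chloromethyl methyl ether, COCCl
Why: Williamson-type O-alkylation (MOM protection) in which the two non-chelated, more acidic hydroxyls react and the OH hydrogen-bonded to the aldehyde stays free.

Step 2
Reactants: 2 2-hydroxy-4,6-bis(methoxymethoxy)benzaldehyde
Product: 3 2-(benzyloxy)-4,6-bis(methoxymethoxy)benzaldehyde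
Conditions: BnBr (1.2 equiv), K2CO3, DMF, 60 °C
Reagents that add atoms: benzyl bromide, BrCc1ccccc1
Why: Williamson etherification of the remaining chelated phenol under forcing conditions, MOM acetals being stable to base.

Step 3
Reactants: 3 2-(benzyloxy)-4,6-bis(methoxymethoxy)benzaldehyde; 4 1-[4-(benzyloxy)phenyl]ethan-1-one
Product: 5 (E)-3-[2-(benzyloxy)-4,6-bis(methoxymethoxy)phenyl]-1-[4-(benzyloxy)phenyl]prop-2-en-1-one
Conditions: KOH, EtOH/THF, rt
Reagents that add atoms: none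
Why: Claisen–Schmidt (crossed aldol) condensation of a non-enolisable, fully protected aldehyde with a methyl ketone, giving only the (E)-enone.

Step 4
Reactants: 5 (E)-3-[2-(benzyloxy)-4,6-bis(methoxymethoxy)phenyl]-1-[4-(benzyloxy)phenyl]prop-2-en-1-one
Product: 6 3-[2-(benzyloxy)-4,6-bis(methoxymethoxy)phenyl]-1-[4-(benzyloxy)phenyl]propan-1-one
Conditions: H2 (1 atm), 10% Pd/C, Ph2S (1 mol%), EtOAc, rt
Reagents that add atoms: none
Why: Sulfide-poisoned Pd/C hydrogenation saturates the enone C=C without hydrogenolysing benzyl ethers or reducing the aryl ketone.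

Step 5
Reactants: 6 3-[2-(benzyloxy)-4,6-bis(methoxymethoxy)phenyl]-1-[4-(benzyloxy)phenyl]propan-1-one
Product: 7 3-[2-(benzyloxy)-4,6-dihydroxyphenyl]-1-[4-(benzyloxy)phenyl]propan-1-one
Conditions: conc. HCl (cat.), MeOH/THF, 50 °C; aqueous work-up (reopens any cyclic ketal)
Reagents that add atoms: none
Why: Acid-catalysed acetal methanolysis removes both MOM groups at the ketone stage, before any acid-labile benzylic stereocentre exists, and benzyl aryl ethers are stable.

Step 6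
Reactants: 7 3-[2-(benzyloxy)-4,6-dihydroxyphenyl]-1-[4-(benzyloxy)phenyl]propan-1-one
Product: 8 (1R)-3-[2-(benzyloxy)-4,6-dihydroxyphenyl]-1-[4-(benzyloxy)phenyl]propan-1-ol
Conditions: RuCl[(R,R)-TsDPEN](p-cymene) (1 mol%), HCO2H/Et3N (5:2), EtOAc, 35 °C
Reagents that add atoms: none
Why: Noyori-type asymmetric transfer hydrogenation of an aryl alkyl ketone, the (R,R)-catalyst giving the (R)-carbinol as with acetophenone, with free phenols tolerated.

Step 7
Reactants: 8 (1R)-3-[2-(benzyloxy)-4,6-dihydroxyphenyl]-1-[4-(benzyloxy)phenyl]propan-1-ol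
Product: 9 (2S)-5-(benzyloxy)-2-[4-(benzyloxy)phenyl]chroman-7-ol
Conditions: PPh3, DIAD, THF (0.02 M), 0 °C → rt
Reagents that add atoms: none
Why: Intramolecular Mitsunobu etherification in which the ortho phenol displaces the activated benzylic alcohol by SN2 (6-exo-tet) with inversion, setting flavan C2 as S, while dilution suppresses intermolecular attack by the para phenol.

Step 8
Reactants: 10 1-(2,4,6-trihydroxyphenyl)ethan-1-one
Product: 11 1-[2,4-bis(benzyloxy)-6-hydroxyphenyl]ethan-1-one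
Conditions: BnBr (2.1 equiv), K2CO3, DMF, rt
Reagents that add atoms: benzyl bromide, BrCc1ccccc1
Why: Williamson etherification of the two non-chelated phenols, the OH hydrogen-bonded to the acetyl group being left free.

Step 9
Reactants: 11 1-[2,4-bis(benzyloxy)-6-hydroxyphenyl]ethan-1-one
Product: 13 4,6-bis(benzyloxy)-2-hydroxybenzofuran-3(2H)-one, via 2-[2,4-bis(benzyloxy)-6-hydroxyphenyl]-2-oxoacetaldehyde 12 (not isolated)
Conditions: SeO2 (1.3 equiv), 1,4-dioxane/H2O (20:1), 90 °C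
Reagents that add atoms: selenium dioxide, O=[Se]=O
Why: Riley oxidation of the aryl methyl ketone to the aryl glyoxal, which the ortho phenol traps as the five-membered cyclic hemiacetal (racemic, of no consequence).

Step 10
Reactants: 9 (2S)-5-(benzyloxy)-2-[4-(benzyloxy)phenyl]chroman-7-ol; 13 4,6-bis(benzyloxy)-2-hydroxybenzofuran-3(2H)-one
Product: 14 4,6-bis(benzyloxy)-2-{(2S)-5-(benzyloxy)-2-[4-(benzyloxy)phenyl]-7-hydroxychroman-8-yl}benzofuran-3(2H)-one
Conditions: BF3·OEt2 (20 mol%), 4 Å MS, CH2Cl2, −40 → 0 °C, 9 in slight excess; product kept under argon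
Reagents that add atoms: none
Why: Friedel–Crafts C-arylation in which the Lewis acid ionises the hemiacetal to an oxocarbenium ion that the phloroglucinol-type ring attacks at C8, the less hindered position ortho to the free 7-OH; the new C2–H centre is enolisable, is obtained as both epimers and is erased in step 11.

Step 11
Reactants: 14 4,6-bis(benzyloxy)-2-{(2S)-5-(benzyloxy)-2-[4-(benzyloxy)phenyl]-7-hydroxychroman-8-yl}benzofuran-3(2H)-one; 15 4-hydroxybenzaldehyde
Product: 18 (2S,2'S,8'S)-4,6,5'-tris(benzyloxy)-2'-[4-(benzyloxy)phenyl]-8'-(4-hydroxyphenyl)-3',4'-dihydro-2'H,3H,8'H-spiro[benzofuran-2,9'-furo[2,3-h]chromen]-3-one, via (2S)-4,6-bis(benzyloxy)-2-{(2S)-5-(benzyloxy)-2-[4-(benzyloxy)phenyl]-7-hydroxychroman-8-yl}-2-[hydroxy(4-hydroxyphenyl)methyl]benzofuran-3(2H)-one 16 (not isolated), via (2R)-4,6-bis(benzyloxy)-2-{(2S)-5-(benzyloxy)-2-[4-(benzyloxy)phenyl]-7-hydroxychroman-8-yl}-2-[(4-oxocyclohexa-2,5-dien-1-ylidene)methyl]benzofuran-3(2H)-one 17 (not isolated)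
Conditions: 15 (1.5 equiv), TRIP (10 mol%, the enantiomer that gives the drawn spiro configuration), 5 Å MS, toluene/CH2Cl2 (4:1), 40 °C, argon
Reagents that add atoms: none
Why: Proposed new method: chiral-phosphoric-acid-catalysed asymmetric (4+1) annulation of a 2-(2-hydroxyaryl)benzofuran-3(2H)-one with an aldehyde, in which the acid hydrogen-bonds the enol tautomer of 14 and the aldehyde so that C2 adds to one face of the C=O (aldol, sets the quaternary spiro centre S), the same acid dehydrates the p-hydroxybenzylic alcohol 16 to p-quinone methide 17, and the neighbouring 7-OH closes by reversible 5-exo oxa-1,6-addition with the aryl group anti to the C3 carbonyl and cis to the benzofuranone ring oxygen (sets C8' S); the closest known chemistry is phosphoric-acid-catalysed 1,6-addition to p-quinone methides generated in situ from p-hydroxybenzyl alcohols and the asymmetric C2-functionalisation of 2-substituted benzofuran-3(2H)-ones, but an aldehyde has not been used as the one-carbon partner to build this spiro ring.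

Step 12
Reactants: 18 (2S,2'S,8'S)-4,6,5'-tris(benzyloxy)-2'-[4-(benzyloxy)phenyl]-8'-(4-hydroxyphenyl)-3',4'-dihydro-2'H,3H,8'H-spiro[benzofuran-2,9'-furo[2,3-h]chromen]-3-one
Product: 19 daphnodorin C, (2S,2'S,8'S)-4,6,5'-trihydroxy-2',8'-bis(4-hydroxyphenyl)-3',4'-dihydro-2'H,3H,8'H-spiro[benzofuran-2,9'-furo[2,3-h]chromen]-3-one
Conditions: H2 (1 atm), 20% Pd(OH)2/C, THF/MeOH, rt, monitored and stopped at full debenzylation
Reagents that add atoms: none
Why: Neutral hydrogenolysis of the four aryl benzyl ethers, which leaves the cyclic benzylic ethers, the hindered electron-rich aryl ketone and all three stereocentres untouched.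

## Compound list

1 | 2,4,6-trihydroxybenzaldehyde | O=Cc1c(O)cc(O)cc1O | starting material
2 | 2-hydroxy-4,6-bis(methoxymethoxy)benzaldehyde | O=Cc1c(O)cc(OCOC)cc1OCOC | intermediate
3 | 2-(benzyloxy)-4,6-bis(methoxymethoxy)benzaldehyde | O=Cc1c(OCc2ccccc2)cc(OCOC)cc1OCOC | intermediate
4 | 1-[4-(benzyloxy)phenyl]ethan-1-one | CC(=O)c1ccc(OCc2ccccc2)cc1 | starting material
5 | (E)-3-[2-(benzyloxy)-4,6-bis(methoxymethoxy)phenyl]-1-[4-(benzyloxy)phenyl]prop-2-en-1-one | O=C(/C=C/c1c(OCc2ccccc2)cc(OCOC)cc1OCOC)c1ccc(OCc2ccccc2)cc1 | intermediate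
6 | 3-[2-(benzyloxy)-4,6-bis(methoxymethoxy)phenyl]-1-[4-(benzyloxy)phenyl]propan-1-one | O=C(CCc1c(OCc2ccccc2)cc(OCOC)cc1OCOC)c1ccc(OCc2ccccc2)cc1 | intermediate
7 | 3-[2-(benzyloxy)-4,6-dihydroxyphenyl]-1-[4-(benzyloxy)phenyl]propan-1-one | O=C(CCc1c(OCc2ccccc2)cc(O)cc1O)c1ccc(OCc2ccccc2)cc1 | intermediate
8 | (1R)-3-[2-(benzyloxy)-4,6-dihydroxyphenyl]-1-[4-(benzyloxy)phenyl]propan-1-ol | O[C@H](CCc1c(OCc2ccccc2)cc(O)cc1O)c1ccc(OCc2ccccc2)cc1 | intermediate
9 | (2S)-5-(benzyloxy)-2-[4-(benzyloxy)phenyl]chroman-7-ol | Oc1cc(OCc2ccccc2)c2c(c1)O[C@H](c1ccc(OCc3ccccc3)cc1)CC2 | intermediate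
10 | 1-(2,4,6-trihydroxyphenyl)ethan-1-one | CC(=O)c1c(O)cc(O)cc1O | starting material
11 | 1-[2,4-bis(benzyloxy)-6-hydroxyphenyl]ethan-1-one | CC(=O)c1c(O)cc(OCc2ccccc2)cc1OCc1ccccc1 | intermediate
12 | 2-[2,4-bis(benzyloxy)-6-hydroxyphenyl]-2-oxoacetaldehyde (not isolated) | O=CC(=O)c1c(O)cc(OCc2ccccc2)cc1OCc1ccccc1 | intermediate
13 | 4,6-bis(benzyloxy)-2-hydroxybenzofuran-3(2H)-one (racemic hemiacetal) | O=C1C(O)Oc2cc(OCc3ccccc3)cc(OCc3ccccc3)c12 | intermediate
14 | 4,6-bis(benzyloxy)-2-{(2S)-5-(benzyloxy)-2-[4-(benzyloxy)phenyl]-7-hydroxychroman-8-yl}benzofuran-3(2H)-one (both C2 epimers, interconverting through the enol) | O=C1C(c2c(O)cc(OCc3ccccc3)c3c2O[C@H](c2ccc(OCc4ccccc4)cc2)CC3)Oc2cc(OCc3ccccc3)cc(OCc3ccccc3)c12 | intermediate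
15 | 4-hydroxybenzaldehyde | O=Cc1ccc(O)cc1 | starting material
16 | (2S)-4,6-bis(benzyloxy)-2-{(2S)-5-(benzyloxy)-2-[4-(benzyloxy)phenyl]-7-hydroxychroman-8-yl}-2-[hydroxy(4-hydroxyphenyl)methyl]benzofuran-3(2H)-one (carbinol epimers, not isolated) | O=C1c2c(OCc3ccccc3)cc(OCc3ccccc3)cc2O[C@]1(C(O)c1ccc(O)cc1)c1c(O)cc(OCc2ccccc2)c2c1O[C@H](c1ccc(OCc3ccccc3)cc1)CC2 | intermediate
17 | (2R)-4,6-bis(benzyloxy)-2-{(2S)-5-(benzyloxy)-2-[4-(benzyloxy)phenyl]-7-hydroxychroman-8-yl}-2-[(4-oxocyclohexa-2,5-dien-1-ylidene)methyl]benzofuran-3(2H)-one (same spatial arrangement at C2 as 16 and 18, descriptor changes by priority only; not isolated) | O=C1c2c(OCc3ccccc3)cc(OCc3ccccc3)cc2O[C@]1(C=C1C=CC(=O)C=C1)c1c(O)cc(OCc2ccccc2)c2c1O[C@H](c1ccc(OCc3ccccc3)cc1)CC2 | intermediate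
18 | (2S,2'S,8'S)-4,6,5'-tris(benzyloxy)-2'-[4-(benzyloxy)phenyl]-8'-(4-hydroxyphenyl)-3',4'-dihydro-2'H,3H,8'H-spiro[benzofuran-2,9'-furo[2,3-h]chromen]-3-one (daphnodorin C benzylated on every phenol except that of the 8'-aryl group; 8'-aryl cis to the benzofuranone ring oxygen) | O=C1c2c(OCc3ccccc3)cc(OCc3ccccc3)cc2O[C@]12c1c(cc(OCc3ccccc3)c3c1O[C@H](c1ccc(OCc4ccccc4)cc1)CC3)O[C@H]2c1ccc(O)cc1 | intermediate
19 | daphnodorin C, (2S,2'S,8'S)-4,6,5'-trihydroxy-2',8'-bis(4-hydroxyphenyl)-3',4'-dihydro-2'H,3H,8'H-spiro[benzofuran-2,9'-furo[2,3-h]chromen]-3-one | O=C1c2c(O)cc(O)cc2O[C@]12c1c(cc(O)c3c1O[C@H](c1ccc(O)cc1)CC3)O[C@H]2c1ccc(O)cc1 | target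

## Step count and risks

Total steps: 12. Longest linear sequence: 10 steps (steps 1–7, then 10, 11, 12); steps 8–9 form the second branch, which joins at step 10.

**Step 11 (the proposed new annulation).** It may fail through a slow aldol at the hindered C2, attack of the aldehyde or quinone methide at flavan C6, acid-induced cyclodehydration of 14, low induction at the spiro centre, or the wrong C8' epimer. The fallback uses only known reaction types, with substrate control and separation in place of catalysis. It sets out from 14. Acylation of the 7-OH with commercial 4-(benzyloxy)benzoyl chloride (Et3N, DMAP, CH2Cl2) gives (2S)-5-(benzyloxy)-2-[4-(benzyloxy)phenyl]-8-[4,6-bis(benzyloxy)-3-oxo-2,3-dihydrobenzofuran-2-yl]chroman-7-yl 4-(benzyloxy)benzoate F1. A Baker–Venkataraman-type O→C acyl transfer (LiHMDS, THF, −78 → 0 °C) forms the C2–C bond and gives the cyclic hemiketal 4,6,5'-tris(benzyloxy)-2',8'-bis[4-(benzyloxy)phenyl]-8'-hydroxy-spiro lactol F2. Ionic hydrogenation (Et3SiH, BF3·OEt2, CH2Cl2, −78 → −30 °C) reduces the lactol through its oxocarbenium ion to penta-O-benzyl daphnodorin C F3. The stereoisomers at the spiro centre and C8' are diastereomers because of the (2'S)-flavan centre, so they are separated by chromatography. Hydrogenolysis of F3 under the step 12 conditions comes back to the route at 19.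

**Step 10 (Friedel–Crafts coupling).** It may fail through attack at C6 instead of C8, O-alkylation, reaction through the open glyoxal giving the isomeric benzofuranone, or a second alkylation at C2 of 14. The fallback replaces electrophilic substitution by cross-coupling at a pre-installed C8 bromide. It sets out from 9. MOM protection (MOMCl, K2CO3, acetone) gives (2S)-5-(benzyloxy)-2-[4-(benzyloxy)phenyl]-7-(methoxymethoxy)chromane F4. Bromination with NBS (CH2Cl2, −20 °C), which is C8-selective in 5,7-di-O-alkyl flavans, gives (2S)-5-(benzyloxy)-2-[4-(benzyloxy)phenyl]-8-bromo-7-(methoxymethoxy)chromane F5. Palladium-catalysed ketone α-arylation (Pd2(dba)3, XPhos, K3PO4, toluene, 90 °C) couples F5 with 4,6-bis(benzyloxy)benzofuran-3(2H)-one F6, itself made from commercial 4,6-dihydroxybenzofuran-3(2H)-one with BnBr and K2CO3. The product is 4,6-bis(benzyloxy)-2-{(2S)-5-(benzyloxy)-2-[4-(benzyloxy)phenyl]-7-(methoxymethoxy)chroman-8-yl}benzofuran-3(2H)-one F7. Dilute methanolic HCl at rt removes the MOM group and comes back to the route at 14.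

**Step 7 (Mitsunobu closure).** It may fail through partial SN1 ionisation of the p-benzyloxybenzylic carbinol, which erodes ee, or through intermolecular etherification. The fallback sets the stereocentre by alkene hydrogenation instead of substitution. It sets out from 7. Acid-catalysed cyclodehydration (TsOH cat., toluene, 80 °C, argon) gives 5-(benzyloxy)-2-[4-(benzyloxy)phenyl]-4H-chromen-7-ol F8. Iridium/chiral P,N-ligand-catalysed asymmetric hydrogenation of this 2-aryl-4H-chromene (H2 50 bar, CH2Cl2), a known route to flavans that leaves benzyl ethers intact, comes back to the route at 9 and bypasses 8.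

## Further compounds

F1 | step 11 | (2S)-5-(benzyloxy)-2-[4-(benzyloxy)phenyl]-8-[4,6-bis(benzyloxy)-3-oxo-2,3-dihydrobenzofuran-2-yl]chroman-7-yl 4-(benzyloxy)benzoate | O=C1C(c2c(OC(=O)c3ccc(OCc4ccccc4)cc3)cc(OCc3ccccc3)c3c2O[C@H](c2ccc(OCc4ccccc4)cc2)CC3)Oc2cc(OCc3ccccc3)cc(OCc3ccccc3)c12
F2 | step 11 | (2'S)-4,6,5'-tris(benzyloxy)-2',8'-bis[4-(benzyloxy)phenyl]-8'-hydroxy-3',4'-dihydro-2'H,3H,8'H-spiro[benzofuran-2,9'-furo[2,3-h]chromen]-3-one (lactol, mixture at the spiro and hemiketal carbons) | O=C1c2c(OCc3ccccc3)cc(OCc3ccccc3)cc2OC12c1c(cc(OCc3ccccc3)c3c1O[C@H](c1ccc(OCc4ccccc4)cc1)CC3)OC2(O)c1ccc(OCc2ccccc2)cc1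
F3 | step 11 | (2S,2'S,8'S)-4,6,5'-tris(benzyloxy)-2',8'-bis[4-(benzyloxy)phenyl]-3',4'-dihydro-2'H,3H,8'H-spiro[benzofuran-2,9'-furo[2,3-h]chromen]-3-one (penta-O-benzyl daphnodorin C, after separation) | O=C1c2c(OCc3ccccc3)cc(OCc3ccccc3)cc2O[C@]12c1c(cc(OCc3ccccc3)c3c1O[C@H](c1ccc(OCc4ccccc4)cc1)CC3)O[C@H]2c1ccc(OCc2ccccc2)cc1
F4 | step 10 | (2S)-5-(benzyloxy)-2-[4-(benzyloxy)phenyl]-7-(methoxymethoxy)chromane | COCOc1cc(OCc2ccccc2)c2c(c1)O[C@H](c1ccc(OCc3ccccc3)cc1)CC2
F5 | step 10 | (2S)-5-(benzyloxy)-2-[4-(benzyloxy)phenyl]-8-bromo-7-(methoxymethoxy)chromane | COCOc1cc(OCc2ccccc2)c2c(c1Br)O[C@H](c1ccc(OCc3ccccc3)cc1)CC2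
F6 | step 10 | 4,6-bis(benzyloxy)benzofuran-3(2H)-one | O=C1COc2cc(OCc3ccccc3)cc(OCc3ccccc3)c12
F7 | step 10 | 4,6-bis(benzyloxy)-2-{(2S)-5-(benzyloxy)-2-[4-(benzyloxy)phenyl]-7-(methoxymethoxy)chroman-8-yl}benzofuran-3(2H)-one | O=C1C(c2c(OCOC)cc(OCc3ccccc3)c3c2O[C@H](c2ccc(OCc4ccccc4)cc2)CC3)Oc2cc(OCc3ccccc3)cc(OCc3ccccc3)c12
F8 | step 7 | 5-(benzyloxy)-2-[4-(benzyloxy)phenyl]-4H-chromen-7-ol | Oc1cc(OCc2ccccc2)c2c(c1)OC(c1ccc(OCc3ccccc3)cc1)=CC2
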